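**Retrosynthetic overview**
1. Target 27 ⇐ C1 silyl ether 26 ⇐ ring-closing metathesis of the C6 2-(acetoxymethyl)acrylate 25, which forms the butenolide C7=C11 bond.
2. 25 ⇐ ten-membered keto silyl ether 18 (C3 reduction, acetylation) ⇐ Ni/Cr-mediated C6–C7 closure of the (Z)-4-oxo-enal 15.
3. 15 (Z-C4=C5 flanked by C3=O and C6=O) ⇐ oxidative ring-opening of the 2,3-disubstituted furan 13; the furan is the masked Z-enedione.
4. 13 ⇐ enone 11 (CBS reduction sets C1) ⇐ amide 5 + mono-lithiated symmetric 2,5-diiodohexa-1,5-diene 8 (supplies C7–C10 and C14).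
5. 5 ⇐ furan-3-ylmethanol by Eschenmoser–Claisen rearrangement (supplies C15, C2, C1). Ring order: ten-membered carbocycle (step 7), then butenolide (step 12).

Assumption: compounds 1, 2, 6 and 22 are purchased; locants C1–C15 in descriptive names follow the germacrane numbering of the target (ring C1–C10, C12 = lactone C=O, C13 = CH2OAc, C14 = CH2 on C10, C15 = CH3 on C4).

**Step 1**
Reactants: 1 furan-3-ylmethanol; 2 1,1-dimethoxy-N,N-dimethylethanamine (N,N-dimethylacetamide dimethyl acetal)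
Product: 5 N,N-dimethyl-2-(3-methylfuran-2-yl)acetamide, via ketene N,O-acetal 3 (not isolated), via 3-methylidene-2,3-dihydrofuran 4 (not isolated)
Conditions: 2 (2 equiv), xylenes, 140 °C, MeOH distilled off, 16 h
Reagents that add atoms: none
Why: Eschenmoser–Claisen rearrangement, in which the [3,3] shift of 3 across the furan C2=C3 bond gives dearomatized 4 that re-aromatizes by hydrogen shift, so the CH2O carbon becomes the C15 methyl and C2–C1 sits on the neighbouring ring carbon (no stereocenter).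

**Step 2**
Reactants: 6 hexa-1,5-diyne
Product: 8 2,5-diiodohexa-1,5-diene, via 2-iodohex-1-en-5-yne 7 (not isolated)
Conditions: NaI (2.5 equiv), Me3SiCl (2.5 equiv), H2O (1.25 equiv), MeCN, 0 °C → rt
Reagents that add atoms: sodium iodide, [Na+].[I-]
Why: Markovnikov hydroiodination of both terminal alkynes by HI generated in the flask gives the symmetric bis(2-iodoalkene).

**Step 3**
Reactants: 8 2,5-diiodohexa-1,5-diene; 5 N,N-dimethyl-2-(3-methylfuran-2-yl)acetamide
Product: 11 6-iodo-3-methylidene-1-(3-methylfuran-2-yl)hept-6-en-2-one, via alkenyllithium 9 (not isolated), via lithium hemiaminal alkoxide 10 (not isolated)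
Conditions: 8 (2.5 equiv), t-BuLi (2.0 equiv), Et2O, −78 °C; then 5 (1.0 equiv), −78 → −30 °C; cold 1 M HCl
Reagents that add atoms: none
Why: Iodine–lithium exchange at one of the two equivalent vinyl iodides (excess 8 keeps it single) followed by acyl substitution on the tertiary amide, whose tetrahedral adduct 10 persists until the acid quench and prevents over-addition; this breaks the symmetry of 8.

**Step 4**
Reactants: 11 6-iodo-3-methylidene-1-(3-methylfuran-2-yl)hept-6-en-2-one
Product: 12 (2R)-6-iodo-3-methylidene-1-(3-methylfuran-2-yl)hept-6-en-2-ol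
Conditions: (S)-2-methyl-CBS-oxazaborolidine (0.2 equiv), catecholborane (1.8 equiv), toluene, −78 °C; MeOH, then aq. NaOH
Reagents that add atoms: none
Why: Corey–Bakshi–Shibata reduction, with the 1,1-disubstituted alkenyl group as the large and CH2-furyl as the small substituent, so the (S)-catalyst delivers hydride to give the (R)-carbinol (C1); catecholborane at −78 °C leaves the alkenes alone.

**Step 5**
Reactants: 12 (2R)-6-iodo-3-methylidene-1-(3-methylfuran-2-yl)hept-6-en-2-ol
Product: 13 tert-butyl{[(2R)-6-iodo-3-methylidene-1-(3-methylfuran-2-yl)hept-6-en-2-yl]oxy}dimethylsilane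
Conditions: TBSCl, imidazole, DMF, rt
Reagents that add atoms: tert-butyldimethylsilyl chloride, CC(C)(C)[Si](C)(C)Cl
Why: Standard silylation; the C1 oxygen must stay masked until the end so that only the C3 and C6 oxygens are acylated later.

**Step 6**
Reactants: 13 tert-butyl{[(2R)-6-iodo-3-methylidene-1-(3-methylfuran-2-yl)hept-6-en-2-yl]oxy}dimethylsilane
Product: 15 (2Z,6R)-6-[(tert-butyldimethylsilyl)oxy]-10-iodo-3-methyl-7-methylidene-4-oxoundeca-2,10-dienal, via bromohydroxydihydrofuran 14 (not isolated)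
Conditions: NBS (1.05 equiv), NaHCO3 (2 equiv), acetone/H2O 10:1, −20 °C, dark, 30 min; used at once
Reagents that add atoms: water, O
Why: Oxidative dearomatization of the furan (bromination at the free α-carbon, water at the substituted α-carbon, collapse of 14 with loss of HBr) unveils the C3 ketone and C6 aldehyde, and because both carbons were held by the ring oxygen the C4=C5 bond is formed as the Z isomer; the furan reacts far faster with NBS than the 1,1-disubstituted alkenes.

**Step 7**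
Reactants: 15 (2Z,6R)-6-[(tert-butyldimethylsilyl)oxy]-10-iodo-3-methyl-7-methylidene-4-oxoundeca-2,10-dienal
Product: 18 (2Z,4R,9R)-9-[(tert-butyldimethylsilyl)oxy]-2-methyl-5,8-dimethylidene-4-[(trimethylsilyl)oxy]cyclodec-2-en-1-one, via alkenylchromium dichloride 16 (not isolated), via chromium alkoxide 17 (not isolated)
Conditions: CrCl2 (10 equiv), NiCl2 (5 mol %), Me3SiCl (4 equiv), THF/DMF 3:1, slow addition of 15 to 0.002 M, rt
Reagents that add atoms: chlorotrimethylsilane, C[Si](C)(C)Cl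
Why: Nozaki–Hiyama–Kishi macrocyclization, in which the alkenylchromium 16 (trivalent chromium) adds to the aldehyde rather than the hindered conjugated ketone and Me3SiCl silylates alkoxide 17 before it can add to the cis C3 ketone as a bridged hemiketal; C6 is set by substrate control from C1 (attack on the aldehyde face away from the C1 silyloxy group in the ring-closing conformer is taken to give 6R), which is the least secure stereochemical call of the route.

**Step 8**
Reactants: 18 (2Z,4R,9R)-9-[(tert-butyldimethylsilyl)oxy]-2-methyl-5,8-dimethylidene-4-[(trimethylsilyl)oxy]cyclodec-2-en-1-one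
Product: 19 (1S,2Z,4R,9R)-9-[(tert-butyldimethylsilyl)oxy]-2-methyl-5,8-dimethylidene-4-[(trimethylsilyl)oxy]cyclodec-2-en-1-ol
Conditions: (R)-2-methyl-CBS-oxazaborolidine (0.3 equiv), catecholborane (2 equiv), toluene/CH2Cl2, −78 °C; MeOH
Reagents that add atoms: none
Why: Corey–Bakshi–Shibata 1,2-reduction under catalyst control, with the α-methyl alkenyl side (C4) as the large and C2H2 as the small group, so the (R)-catalyst gives the (3S)-allylic alcohol.

**Step 9**
Reactants: 19 (1S,2Z,4R,9R)-9-[(tert-butyldimethylsilyl)oxy]-2-methyl-5,8-dimethylidene-4-[(trimethylsilyl)oxy]cyclodec-2-en-1-ol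
Product: 21 (1S,2Z,4R,9R)-9-[(tert-butyldimethylsilyl)oxy]-4-hydroxy-2-methyl-5,8-dimethylidenecyclodec-2-en-1-yl acetate, via C6 trimethylsilyl ether acetate 20 (not isolated)
Conditions: Ac2O, pyridine, DMAP (cat.), CH2Cl2, 0 °C; then 10 % aq. citric acid, MeOH, 0 °C
Reagents that add atoms: acetic anhydride, CC(=O)OC(C)=O
Why: Acetylation of the only free hydroxyl (C3) followed by mild acid cleavage of the labile secondary trimethylsilyl ether, which the tert-butyldimethylsilyl ether survives; C6–OH is freed only now that C3 is no longer a ketone, so no hemiketal can form.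

**Step 10**
Reactants: 22 2-(hydroxymethyl)prop-2-enoic acid
Product: 23 2-[(acetyloxy)methyl]prop-2-enoic acid
Conditions: AcCl (2.5 equiv), CH2Cl2, 0 °C → rt; then H2O
Reagents that add atoms: acetyl chloride, CC(=O)Cl
Why: O-acetylation of the primary alcohol; any mixed anhydride is hydrolysed on aqueous work-up.

**Step 11**
Reactants: 23 2-[(acetyloxy)methyl]prop-2-enoic acid; 21 (1S,2Z,4R,9R)-9-[(tert-butyldimethylsilyl)oxy]-4-hydroxy-2-methyl-5,8-dimethylidenecyclodec-2-en-1-yl acetate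
Product: 25 (1R,2Z,4S,6R)-4-(acetyloxy)-6-[(tert-butyldimethylsilyl)oxy]-3-methyl-7,10-dimethylidenecyclodec-2-en-1-yl 2-[(acetyloxy)methyl]prop-2-enoate, via acid chloride 24 (not isolated)
Conditions: 23, (COCl)2 (1.1 equiv), DMF (cat.), CH2Cl2, 0 °C → rt; then 21, 2,6-lutidine, CH2Cl2, −20 → 0 °C
Reagents that add atoms: none
Why: Acylation of the C6 alcohol by the acid chloride with retention at C6; a hindered non-nucleophilic base is used because nucleophilic amines attack 2-(acetoxymethyl)acrylates in an SN2' sense.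

**Step 12**
Reactants: 25 (1R,2Z,4S,6R)-4-(acetyloxy)-6-[(tert-butyldimethylsilyl)oxy]-3-methyl-7,10-dimethylidenecyclodec-2-en-1-yl 2-[(acetyloxy)methyl]prop-2-enoate
Product: 26 (1R,3S,6R,4Z)-3,13-diacetoxy-1-[(tert-butyldimethylsilyl)oxy]germacra-4,7(11),10(14)-trien-12,6-olide
Conditions: second-generation Hoveyda–Grubbs catalyst (10 mol %), toluene, 0.005 M, 80 °C, argon sparge
Reagents that add atoms: none
Why: Ring-closing metathesis between the C7 methylidene and the acrylate joins C7 to C11 as the tetrasubstituted butenolide olefin with loss of ethene; five-membered ring closure is favoured over any reaction at the C10 methylidene, and no stereocenter is touched.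

**Step 13**
Reactants: 26 (1R,3S,6R,4Z)-3,13-diacetoxy-1-[(tert-butyldimethylsilyl)oxy]germacra-4,7(11),10(14)-trien-12,6-olide
Product: 27 (1R,3S,6R,4Z)-3,13-diacetoxy-1-hydroxygermacra-4,7(11),10(14)-trien-12,6-olide (CNP0227830.1)
Conditions: HF·pyridine, pyridine, THF, 0 °C → rt
Reagents that add atoms: none
Why: Acidic fluoride desilylation frees the C1 alcohol without the basic conditions that would endanger the acidic C6–H of the butenolide or the acetates.

**Compound list**
1 | furan-3-ylmethanol | OCc1ccoc1 | starting material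
2 | 1,1-dimethoxy-N,N-dimethylethanamine | CC(OC)(OC)N(C)C | starting material
3 | 1-(furan-3-ylmethoxy)-N,N-dimethylethenamine (ketene N,O-acetal) | C=C(N(C)C)OCc1ccoc1 | intermediate (not isolated)
4 | N,N-dimethyl-2-(3-methylidene-2,3-dihydrofuran-2-yl)acetamide | C=C1C=COC1CC(=O)N(C)C | intermediate (not isolated)
5 | N,N-dimethyl-2-(3-methylfuran-2-yl)acetamide | Cc1ccoc1CC(=O)N(C)C | intermediate
6 | hexa-1,5-diyne | C#CCCC#C | starting material
7 | 2-iodohex-1-en-5-yne | C=C(I)CCC#C | intermediate (not isolated)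
8 | 2,5-diiodohexa-1,5-diene | C=C(I)CCC(I)=C | intermediate
9 | (5-iodohexa-1,5-dien-2-yl)lithium | [Li]C(=C)CCC(I)=C | intermediate (not isolated)
10 | lithium 2-(dimethylamino)-6-iodo-3-methylidene-1-(3-methylfuran-2-yl)hept-6-en-2-olate | Cc1ccoc1CC([O-])(N(C)C)C(=C)CCC(I)=C.[Li+] | intermediate (not isolated)
11 | 6-iodo-3-methylidene-1-(3-methylfuran-2-yl)hept-6-en-2-one | Cc1ccoc1CC(=O)C(=C)CCC(I)=C | intermediate
12 | (2R)-6-iodo-3-methylidene-1-(3-methylfuran-2-yl)hept-6-en-2-ol | Cc1ccoc1C[C@@H](O)C(=C)CCC(I)=C | intermediate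
13 | tert-butyl{[(2R)-6-iodo-3-methylidene-1-(3-methylfuran-2-yl)hept-6-en-2-yl]oxy}dimethylsilane | Cc1ccoc1C[C@@H](O[Si](C)(C)C(C)(C)C)C(=C)CCC(I)=C | intermediate
14 | 5-bromo-2-{(2R)-2-[(tert-butyldimethylsilyl)oxy]-6-iodo-3-methylidenehept-6-en-1-yl}-3-methyl-2,5-dihydrofuran-2-ol | CC1=CC(Br)OC1(O)C[C@@H](O[Si](C)(C)C(C)(C)C)C(=C)CCC(I)=C | intermediate (not isolated)
15 | (2Z,6R)-6-[(tert-butyldimethylsilyl)oxy]-10-iodo-3-methyl-7-methylidene-4-oxoundeca-2,10-dienal | O=C/C=C(/C)C(=O)C[C@@H](O[Si](C)(C)C(C)(C)C)C(=C)CCC(I)=C | intermediate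
16 | alkenylchromium dichloride from 15 (C7–CrCl2, trivalent chromium) | O=C/C=C(/C)C(=O)C[C@@H](O[Si](C)(C)C(C)(C)C)C(=C)CCC(=C)[Cr](Cl)Cl | intermediate (not isolated)
17 | ring-closed C6 alkoxide on CrCl2 (trivalent chromium) | C=C1CCC(=C)[C@H](O[Cr](Cl)Cl)/C=C(/C)C(=O)C[C@H]1O[Si](C)(C)C(C)(C)C | intermediate (not isolated)
18 | (2Z,4R,9R)-9-[(tert-butyldimethylsilyl)oxy]-2-methyl-5,8-dimethylidene-4-[(trimethylsilyl)oxy]cyclodec-2-en-1-one | C=C1CCC(=C)[C@H](O[Si](C)(C)C)/C=C(/C)C(=O)C[C@H]1O[Si](C)(C)C(C)(C)C | intermediate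
19 | (1S,2Z,4R,9R)-9-[(tert-butyldimethylsilyl)oxy]-2-methyl-5,8-dimethylidene-4-[(trimethylsilyl)oxy]cyclodec-2-en-1-ol | C=C1CCC(=C)[C@H](O[Si](C)(C)C)/C=C(/C)[C@@H](O)C[C@H]1O[Si](C)(C)C(C)(C)C | intermediate
20 | (1S,2Z,4R,9R)-9-[(tert-butyldimethylsilyl)oxy]-2-methyl-5,8-dimethylidene-4-[(trimethylsilyl)oxy]cyclodec-2-en-1-yl acetate | C=C1CCC(=C)[C@H](O[Si](C)(C)C)/C=C(/C)[C@@H](OC(C)=O)C[C@H]1O[Si](C)(C)C(C)(C)C | intermediate (not isolated)
21 | (1S,2Z,4R,9R)-9-[(tert-butyldimethylsilyl)oxy]-4-hydroxy-2-methyl-5,8-dimethylidenecyclodec-2-en-1-yl acetate | C=C1CCC(=C)[C@H](O)/C=C(/C)[C@@H](OC(C)=O)C[C@H]1O[Si](C)(C)C(C)(C)C | intermediate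
22 | 2-(hydroxymethyl)prop-2-enoic acid | OCC(=C)C(=O)O | starting material
23 | 2-[(acetyloxy)methyl]prop-2-enoic acid | CC(=O)OCC(=C)C(=O)O | intermediate
24 | 2-[(acetyloxy)methyl]prop-2-enoyl chloride | CC(=O)OCC(=C)C(=O)Cl | intermediate (not isolated)
25 | (1R,2Z,4S,6R)-4-(acetyloxy)-6-[(tert-butyldimethylsilyl)oxy]-3-methyl-7,10-dimethylidenecyclodec-2-en-1-yl 2-[(acetyloxy)methyl]prop-2-enoate | C=C1CCC(=C)[C@H](OC(=O)C(=C)COC(C)=O)/C=C(/C)[C@@H](OC(C)=O)C[C@H]1O[Si](C)(C)C(C)(C)C | intermediate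
26 | (1R,3S,6R,4Z)-3,13-diacetoxy-1-[(tert-butyldimethylsilyl)oxy]germacra-4,7(11),10(14)-trien-12,6-olide | C=C1CCC2=C(COC(C)=O)C(=O)O[C@@H]2/C=C(/C)[C@@H](OC(C)=O)C[C@H]1O[Si](C)(C)C(C)(C)C | intermediate
27 | (1R,3S,6R,4Z)-3,13-diacetoxy-1-hydroxygermacra-4,7(11),10(14)-trien-12,6-olide | C=C1CCC2=C(COC(C)=O)C(=O)O[C@@H]2/C=C(/C)[C@@H](OC(C)=O)C[C@H]1O | target

**Step count and risks**
Total: 13 steps. Longest linear sequence: 11 steps (1, 3, 4, 5, 6, 7, 8, 9, 11, 12, 13).

Step 7 (ten-membered ring closure and C6 configuration). The closure competes with seven-membered attack on the C3 ketone, and the facial selectivity at C6 rests on remote substrate control. Fallback, setting out from 15 and coming back at 21: if the closure delivers mainly the C6 epimer (4S,9R)-silyl ether ketone F1, it is carried through the conditions of steps 8 and 9 to the (1S,4S,9R)-alcohol F2 and the (1S,4S,9R)-hydroxy acetate F3. The C6 carbinol is then inverted by a Mitsunobu reaction with chloroacetic acid (PPh3, diisopropyl azodicarboxylate, toluene, 0 °C) to the (6R)-chloroacetate F4, and the chloroacetyl group is removed selectively with thiourea and NaHCO3 in EtOH to give 21. C6 is thus set by inversion instead of directly.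

Step 12 (tetrasubstituted olefin by metathesis). Both partners are 1,1-disubstituted and one is electron-poor. Fallback, setting out from 13 and coming back at 26: the lactone carbonyl is brought in before ring closure instead of after it. Treating 13 with LiN(i-Pr)2 (3 equiv, THF, −78 → −20 °C) eliminates HI to the acetylide, which is trapped with ClCO2Me to give the alkynoate F5. Conjugate addition of iodide with formaldehyde trapping (MgI2, CH2O, CH2Cl2, 0 °C) gives the (Z)-3-iodo-2-(hydroxymethyl)enoate F6. Furan opening as in step 6 gives the keto-enal F7. Ni/Cr closure (CrCl2, NiCl2 cat., THF/DMF, high dilution) now forms C6–C7, and the C6 alkoxide lactonizes onto the cis ester to give the 13-hydroxy-3-oxo butenolide F8. (R)-CBS reduction gives the 3,13-diol F9, and Ac2O/pyridine acetylates both hydroxyls to 26. The iodide/formaldehyde step in the presence of the furan is the weak point of this fallback.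

Step 3 (organolithium acylation of an enolizable amide). The alkenyllithium may deprotonate the amide α-position, and the α-methylidene ketone is sensitive. Fallback, setting out from 5 and coming back at 11: amide 5 is reduced with Cp2Zr(H)Cl (THF, rt) to 2-(3-methylfuran-2-yl)acetaldehyde F10. F10 is coupled with excess 8 under non-basic Ni/Cr conditions (CrCl2, NiCl2 cat., DMF) to the racemic alcohol F11, which is oxidized with Dess–Martin periodinane to enone 11.

**Further compounds**
F1 | step 7 | (2Z,4S,9R)-9-[(tert-butyldimethylsilyl)oxy]-2-methyl-5,8-dimethylidene-4-[(trimethylsilyl)oxy]cyclodec-2-en-1-one | C=C1CCC(=C)[C@@H](O[Si](C)(C)C)/C=C(/C)C(=O)C[C@H]1O[Si](C)(C)C(C)(C)C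
F2 | step 7 | (1S,2Z,4S,9R)-9-[(tert-butyldimethylsilyl)oxy]-2-methyl-5,8-dimethylidene-4-[(trimethylsilyl)oxy]cyclodec-2-en-1-ol | C=C1CCC(=C)[C@@H](O[Si](C)(C)C)/C=C(/C)[C@@H](O)C[C@H]1O[Si](C)(C)C(C)(C)C
F3 | step 7 | (1S,2Z,4S,9R)-9-[(tert-butyldimethylsilyl)oxy]-4-hydroxy-2-methyl-5,8-dimethylidenecyclodec-2-en-1-yl acetate | C=C1CCC(=C)[C@@H](O)/C=C(/C)[C@@H](OC(C)=O)C[C@H]1O[Si](C)(C)C(C)(C)C
F4 | step 7 | (1R,2Z,4S,6R)-4-(acetyloxy)-6-[(tert-butyldimethylsilyl)oxy]-3-methyl-7,10-dimethylidenecyclodec-2-en-1-yl chloroacetate | C=C1CCC(=C)[C@H](OC(=O)CCl)/C=C(/C)[C@@H](OC(C)=O)C[C@H]1O[Si](C)(C)C(C)(C)C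
F5 | step 12 | methyl (7R)-7-[(tert-butyldimethylsilyl)oxy]-6-methylidene-8-(3-methylfuran-2-yl)oct-2-ynoate | Cc1ccoc1C[C@@H](O[Si](C)(C)C(C)(C)C)C(=C)CCC#CC(=O)OC
F6 | step 12 | methyl (2Z,7R)-7-[(tert-butyldimethylsilyl)oxy]-2-(hydroxymethyl)-3-iodo-6-methylidene-8-(3-methylfuran-2-yl)oct-2-enoate | Cc1ccoc1C[C@@H](O[Si](C)(C)C(C)(C)C)C(=C)CC/C(I)=C(\CO)C(=O)OC
F7 | step 12 | methyl (2Z,7R,10Z)-7-[(tert-butyldimethylsilyl)oxy]-2-(hydroxymethyl)-3-iodo-10-methyl-6-methylidene-9,12-dioxododeca-2,10-dienoate | O=C/C=C(/C)C(=O)C[C@@H](O[Si](C)(C)C(C)(C)C)C(=C)CC/C(I)=C(\CO)C(=O)OC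
F8 | step 12 | (1R,6R,4Z)-1-[(tert-butyldimethylsilyl)oxy]-13-hydroxy-3-oxogermacra-4,7(11),10(14)-trien-12,6-olide | C=C1CCC2=C(CO)C(=O)O[C@@H]2/C=C(/C)C(=O)C[C@H]1O[Si](C)(C)C(C)(C)C
F9 | step 12 | (1R,3S,6R,4Z)-1-[(tert-butyldimethylsilyl)oxy]-3,13-dihydroxygermacra-4,7(11),10(14)-trien-12,6-olide | C=C1CCC2=C(CO)C(=O)O[C@@H]2/C=C(/C)[C@@H](O)C[C@H]1O[Si](C)(C)C(C)(C)C
F10 | step 3 | 2-(3-methylfuran-2-yl)acetaldehyde | Cc1ccoc1CC=O
F11 | step 3 | rac-6-iodo-3-methylidene-1-(3-methylfuran-2-yl)hept-6-en-2-ol | Cc1ccoc1CC(O)C(=C)CCC(I)=C
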